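L, the ring, is what you want from this flask, and the flask starts losing it again soon after making it. J is the limiting reagent in this flask, the E charge being larger.

| setting | grey | ochre | flask |
|---|---|---|---|
| J | 1.5 M | 1.5 M | 1.5 M |
| E | 1.4 M (fed, over 1.0 min) | 2 M (fed, over 1.0 min) | 2.70 M (fed, over 1.0 min) |
| remark | run made earlier; the fed solution adds 0.50 times the starting volume | run made earlier; the fed solution adds 0.50 times the starting volume | the fed solution adds 0.50 times the starting volume |
| time |  |  | 6.0 min |

- grey (time / min: L / %, J / %): 0.333: 9, 73; 0.500: 9, 57; 0.833: 20, 22; 1.33: 35, 4; 2.00: 34, 2; 3.00: 28, 2; 5.00: 18, 0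
- ochre (time / min: L / %, J / %): 0.333: 8, 63; 0.500: 15, 43; 0.833: 33, 9; 1.33: 45, 1; 2.00: 45, 0; 3.00: 31, 3; 5.00: 19, 2

(readings scatter by 1.5 percentage points)

- time, not beyond 6.0 min, at which the flask holds most L
- the amount of L, in percent of the J charged, at that time
- the first time at which L reaches 26%, in the same percent, in min

- charges are per starting volume, the dose included; the dosed solution carries all of it
- the analysis behind the earlier runs scatters by 1.5 percentage points, standard deviation

My own reckoning builds the flask up one process at a time. Take the main step by itself, each E turning one J into L. The feed of 2.70 M min⁻¹ then meets the J charge in 0.556 min, and L stands at 100%.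

Now add the waste. At 1.33 min J reads 4% in grey and 1% in ochre, yet L reads 35% and 45%, so part of the J stands as neither. A straight line in the E charge through those two L readings brings L in this flask, at that time, down to 56.7%.

Then add the tail. With J reading 2% in grey and 0% in ochre at 2.00 min, L still falls, and you can replace each curve by one mean constant up to 5.00 min: 0.212 min⁻¹ in grey, 0.287 min⁻¹ in ochre. Their mean, 0.250 min⁻¹, is the tail constant, the mean first-order rate at which L falls from 2.00 min on. It is a reading, and it means a half-life of 2.78 min.

The forecast puts the peak at 54% (47% to 62%) at 1.3 min (1.05 min to 1.7 min), with L reaching 26% at 0.57 min (0.48 min to 0.68 min): “Extrapolating to 2.7 M with some saturation gives about 54%”. That peak lies below the 56.7% of my straight line.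

The flask gives 51.9% at 1.26 min and reaches 26% at 0.550 min, all inside those ranges.

    J + E → D (k = 0.180 M⁻¹ s⁻¹)
    D → L (k = 0.0650 s⁻¹)
    J + D → G (k = 0.00480 M⁻¹ s⁻¹)
    L ⇌ Z (K = 13.0, k = 0.00460 s⁻¹)
    J + L → Q (k = 0.0630 M⁻¹ s⁻¹)

With J as charged, L has a half-life of 0.12 min by J + L → Q, shorter than the 2.5 min of the forward step L → Z alone. In this flask Q stands at 30.1% at 1.00 min and at 30.2% at 6.00 min, while Z climbs from 6.36% to 48.4%. From the peak, 0.250 min⁻¹ gives 15.9% at 6.00 min, where the flask holds 17.2%. For the same recipe read at 2.50 min, it gives 38.1%, and that neighbour holds 40.1%.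

Readings and results were generated by integration from invented constants.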